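## The problem

Locants used throughout: C1–C7 for the acyl chain (C1 the ester carbonyl, C7 the pyranone carbon bonded to C6, C8–C11 the remaining ring carbons) and C1'–C9' for the alcohol part.

Target 33 is an ester that joins two open-chain polypropionate pieces through a hindered secondary oxygen: an acyl chain whose C7 belongs to a fully substituted 4-pyranone ring (6-ethyl-3,5-dimethyl), and a nine-carbon alcohol part with ketones at C3' and C7'. Apart from the flat pyranone there is no ring to serve as a template, so every stereocentre must be set in acyclic chemistry: C2 (R), C3 (R), C4 (S) and C6 (S) in the acyl chain, and C4' and C6' (both R) in the alcohol part, where C5' is not a stereocentre because its two arms are identical. In a zigzag drawing C2-Me/C3-OH and C3-OH/C4-Me are both anti and the C4 and C6 methyl groups are anti across the C5 carbonyl; the alcohol part is the chiral syn,anti triad. The molecule is fragile: C3-OH/C5=O is a β-hydroxy ketone (retro-aldol, dehydration), C6-H is acidified by both the C5 ketone and the pyranone ring, the two β-acyloxy ketone units of the alcohol part can expel the carboxylate by E1cB elimination, and the ester is α-branched on both sides. The C5 ketone therefore has to appear last, so C5 must travel as a protected carbinol. That is also the opportunity: with C5 at the alcohol level, C2(Me)–C3(OH)–C4(Me)–C5(OH)–C6(Me) is pseudo-C2-symmetric about C4, with C2/C3 and C6/C5 the same anti methyl/carbinol pair in the same absolute sense. Both pairs can then be made in one operation from an achiral three-carbon diol, and C4 needs only the correct choice of which terminus becomes C1. The non-stereogenic C5' has the corollary that the configuration of its carbinol precursor is irrelevant as long as C4' and C6' are right.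

## Retrosynthesis

**Redox and protecting-group endgame (33 ⇐ 32 ⇐ 31 ⇐ 30).** No skeletal bond is cut. The free O3 hydroxyl is traced to the silyl ether 32. The C5 and C7' ketones are traced to the diol 31, and its two hydroxyls to the bis(triethylsilyl) ether 30. This order keeps the epimerisable C6, the β-hydroxy ketone and the second β-acyloxy ketone out of every earlier step. It asks for a silyl pair that can be removed in two stages, a non-basic oxidant and an acidic final desilylation.

**Ester bond C1–O5' (30 ⇐ 21 + 28).** This is the only cut that divides the molecule into halves of similar size; any C–C cut nearby would leave a linear synthesis. Acid 21 carries the whole acyl chain with the pyranone; alcohol 28 carries C7' as a silyl ether, so it has one ketone instead of two at the coupling. The forward reaction is an acylation of a hindered secondary alcohol by an α-branched acid (Yamaguchi conditions). The configuration at C5' of 28 need not be controlled.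

**Alcohol part (28 ⇐ 13 + 26; 26 ⇐ 24 ⇐ 23 ⇐ 22 + 2).** The C4'–C5' bond is cut as an aldol between pentan-3-one 13 and aldehyde 26. The C6'–C7' bond of 26 is cut as a crotylation of propan-1-ol 22 with acetate 2, followed by silylation (24) and alkene cleavage. The alternative cut at C5'–C6' would require a configurationally labile β-keto aldehyde. The forward aldol must be anti and must attack the Felkin–Anh face, which together place the C4' and C6' methyl groups anti; the C5' and C7' carbinol configurations are lost later and do not matter.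

**Pyranone (21 ⇐ 20 ⇐ 19 ⇐ 18 ⇐ 12 + 16; 16 ⇐ 13 + 14).** The ring is opened at the O–C11 bond to triketone 19, which comes from aldol adduct 18 by oxidation. The C7–C8 bond of 18 is cut to aldehyde 12 and the symmetrical diketone 16, itself from pentan-3-one 13 and propanoic anhydride 14. Cutting at C7–C8 rather than C5–C6 keeps C5 and C6 among the centres set by the key step. The forward steps must not epimerise C6, first α to an aldehyde and then α to the triketone. The carboxyl end is masked as the methyl ester 20 throughout.

**Telling the two ends apart (12 ⇐ 10 ⇐ 9 ⇐ 8 ⇐ 7 ⇐ 6 ⇐ 5).** Aldehyde 12 comes from alkene 10 and this from hydroxy ester 9. Compound 9 arises from the iodomethyl tetrahydropyran 8 by reductive ring opening; 8 comes from alkene 7 by oxidative cleavage to the ester, 7 from alcohol 6 by silylation, and 6 from diol 5 by iodoetherification. Only functional groups change. The iodoetherification ties the hydroxyl anti to the central methyl group (future O3) to the far vinyl group (future C7). This leaves the C1 vinyl group and the O5 hydroxyl free to be converted first, and fixes C4 by assignment. The forward cyclisation must choose one of two diastereotopic hydroxyl/alkene pairings.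

**Key cut: C2–C3 and C5–C6 (5 ⇐ 3 + two molecules of 2; 2 ⇐ 1).** Both bonds are cut at once, which reduces diol 5 with its four stereocentres to achiral 2-methylpropane-1,3-diol 3 and racemic acetate 2 (from but-3-en-2-ol 1). Stepwise aldol or crotylmetal cuts at the same bonds would need an aldehyde, a protecting group and a stoichiometric controller for each bond. The forward reaction must give the anti pair at both ends with the same absolute sense and must go to double addition.

## Roads not taken

**Alternative 1: late pyranone closure from an open-chain triketone.** The cut is the ring O–C11 bond: triketone A2 is cyclodehydrated to the pyranone tert-butyl ester A1.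
- Merits: the closure is mild, the ring is not carried through chain-building, and the tert-butyl ester tolerates basic steps.
- Weak points: the step creates no stereocentre, so the four stereocentres of A2 must come from a linear series of aldol and reduction events, each with its own controller. C6 next to the triketone is at risk. Removal of the tert-butyl ester needs acid that threatens the O5 triethylsilyl ether.
- Comparison: as a ring-forming method this road is equal to the chosen one, which uses the same closure in step 12 on triketone 19. In a linear build-up the two chain ends never have to be told apart, which is an advantage. The chosen plan sets against that the formation of C2, C3, the C5 oxygen and C6 in one catalytic step from an achiral diol.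

**Alternative 2: dihydropyranone template from diene–aldehyde cyclocondensation.** The cuts are C4–C5 and O5–C1: aldehyde A4 and diene A5 combine under BF3·OEt2 to dihydropyranone A3.
- Merits: C6 comes enantiopure from the chiral pool. Felkin–Anh addition sets C5, and the 2,3-trans ring relation then places the C4 methyl anti to the C6 methyl, which is the relation the target needs (the C5 configuration itself is lost on oxidation). The two termini of A3 differ from the start.
- Weak points: A3 holds C1–C3 at the wrong oxidation levels (C3 a ketone, C1/C2 an enol ether). C3 must be reduced to the alcohol cis to the C4 methyl on the ring, against the usual preference for the equatorial alcohol. C2 must be set by face-selective saturation of the enol ether. The ring must then be opened and C1 and C7 oxidised before the pyranone can be built. Lewis-acid control of Felkin–Anh versus chelation and of cis versus trans is seldom complete.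
- Comparison: this road is better in the source of enantiopurity and in needing no end differentiation. The chosen plan pays for its symmetry with steps 3 and 6, but it sets four stereocentres at the correct oxidation level in one step and has no ring to dismantle.

**Alternative 3: meso anti,anti triad by two-directional hydroboration.** Both alkenes of dienyl silyl ether A7 are hydroborated with 9-borabicyclo[3.3.1]nonane and oxidised to the meso diol A6.
- Merits: the anti,anti C2–C3–C4 triad of the target is obtained by substrate control (allylic 1,3-strain) from cheap achiral material, without a chiral reagent or a precious metal, and C4 is set directly.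
- Weak points: A6 is meso, so absolute configuration needs a desymmetrisation. A6 ends at C5, so C6 and C7 must be added by a further stereoselective C–C bond formation that creates the most labile centre of the molecule.
- Comparison: for C2–C4 this road is as good as the chosen one or better. The chosen plan offers instead C6 and the C5 oxygen in the same step as C2 and C3, with absolute control from the catalyst.

Key step: step 2

Abbreviations: TES = triethylsilyl, TBS = tert-butyldimethylsilyl, "pyranyl" = 6-ethyl-3,5-dimethyl-4-oxo-4H-pyran-2-yl.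

Assumption: the target is read as the (4R,6R)-4,6-dimethyl-3,7-dioxononan-5-yl ester (carbinol carbon not a stereocentre) of the (2R,3R,4S,6S) acid.

Assumption: the (S)-SEGPHOS iridium catalyst is taken to give the (3S,4S,6S,7S) diol 5 and the (R)-ligand the (3S,4R) alkenol 23; if the correlation is the reverse, the two ligand enantiomers are exchanged and nothing else changes.

Assumption: the iodomethyl-bearing carbon of 6–8 is drawn as the expected equatorial isomer; its configuration is erased in step 6.

## Route

Step 1
Reactants: 1 but-3-en-2-ol (racemic)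
Product: 2 but-3-en-2-yl acetate (racemic)
Conditions: Ac2O, Et3N, 4-(dimethylamino)pyridine (cat.), CH2Cl2, 0 °C → rt
Reagents that add atoms: acetic anhydride, CC(=O)OC(C)=O
Why: Nucleophile-catalysed O-acylation of an unhindered secondary alcohol; the racemate is wanted because the iridium catalyst ionises both enantiomers to the same crotyl fragment.

Step 2
Reactants: 3 2-methylpropane-1,3-diol; 2 but-3-en-2-yl acetate (4 equiv)
Product: 5 (3S,4S,6S,7S)-3,5,7-trimethylnona-1,8-diene-4,6-diol, via (3S,4S)-2,4-dimethylhex-5-ene-1,3-diol 4 (not isolated)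
Conditions: [Ir(cod)Cl]2 (5 mol %), (S)-SEGPHOS [(S)-5,5'-bis(diphenylphosphino)-4,4'-bi-1,3-benzodioxole] (10 mol %), 4-chloro-3-nitrobenzoic acid (20 mol %), K3PO4, H2O, THF, 70 °C
Reagents that add atoms: none
Why: This is the iridium-catalysed transfer-hydrogenative carbonyl crotylation from the alcohol oxidation level, run twice in one flask on a 1,3-diol, which is the known reaction type for this very diol. The cyclometalated C,O-benzoate complex of trivalent iridium dehydrogenates a CH2OH group to the aldehyde; the iridium hydride is deprotonated to a monovalent iridium species that ionises acetate 2 to a π-crotyl complex, so the alcohol is both hydride donor and aldehyde precursor. The (E)-σ-crotyl isomer adds to the transient aldehyde through a closed chair transition state, which gives the anti methyl/carbinol pair, and the ligand decides the aldehyde face, so the carbinols (C3, C5) and their neighbouring methines (C2, C6) are set by the catalyst in the same absolute sense at both ends. Mono-adduct 4 re-enters the cycle through its remaining CH2OH group and gives 5. No ring is formed. The α-stereocentre of each transient aldehyde (future C4) is labile and need not be controlled, because in 5 this carbon bears two identical arms and is not a stereocentre. The selectivities needed are anti over syn (from the (E)-crotyl geometry in the chair), one facial sense at both carbinols (catalyst control that must override the 1,2-induction of the α-methyl group in the second addition) and double over single addition (excess 2); since two catalyst-controlled events are coupled, the minor enantiomeric pathway should end in separable diastereomers and 5 should be of very high enantiomeric purity.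

Step 3
Reactants: 5 (3S,4S,6S,7S)-3,5,7-trimethylnona-1,8-diene-4,6-diol
Product: 6 (2S,3R,4R,5R,6S)-2-[(2S)-but-3-en-2-yl]-6-(iodomethyl)-3,5-dimethyloxan-4-ol
Conditions: I2, NaHCO3, MeCN, −20 °C
Reagents that add atoms: iodine, II
Why: 6-exo iodoetherification under kinetic conditions, the known way of labelling the ends of this diol; only the pairing in which the hydroxyl anti to the central methyl group (future O3) attacks the far vinyl group (future C7) passes through a chair with the side chain, the C4 methyl and the C5 hydroxyl all equatorial and a single axial methyl at C6, whereas the other pairing needs an all-cis ring with two axial substituents. The new iodomethyl-bearing centre should be equatorial and is erased in step 6.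

Step 4
Reactants: 6 iodomethyl oxan-4-ol from step 3
Product: 7 (2S,3S,4R,5S,6S)-2-[(2S)-but-3-en-2-yl]-6-(iodomethyl)-3,5-dimethyl-4-(triethylsilyloxy)oxane
Conditions: TESOTf, 2,6-lutidine, CH2Cl2, −78 → 0 °C
Reagents that add atoms: triethylsilyl trifluoromethanesulfonate, CC[Si](CC)(CC)OS(=O)(=O)C(F)(F)F
Why: Silyl triflate silylation of the only free hydroxyl (O5); triethylsilyl is chosen because it must later be removed in the presence of the TBS ether at O3.

Step 5
Reactants: 7 TES-protected iodomethyl oxane from step 4
Product: 8 methyl (2R)-2-[(2R,3S,4R,5S,6S)-6-(iodomethyl)-3,5-dimethyl-4-(triethylsilyloxy)oxan-2-yl]propanoate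
Conditions: O3, NaOH (2.5 M in MeOH), CH2Cl2, −78 °C
Reagents that add atoms: ozone, [O-][O+]=O; methanol, CO
Why: Ozonolysis in methanolic NaOH converts the terminal alkene directly into the methyl ester (the hemiacetal and the methoxy hydroperoxide are oxidised and dehydrated in situ), a standard way of turning crotylation adducts into α-methyl-β-alkoxy esters; at −78 °C the C2 stereocentre, the ring ether and the primary iodide should be untouched.

Step 6
Reactants: 8 iodomethyl oxanyl propanoate from step 5
Product: 9 methyl (2R,3R,4S,5S,6S)-3-hydroxy-2,4,6-trimethyl-5-(triethylsilyloxy)oct-7-enoate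
Conditions: activated Zn dust, MeOH/THF, 60 °C
Reagents that add atoms: none
Why: Zinc inserts into the C–I bond and the β-alkoxy organozinc fragments (Boord-type reductive elimination), which returns the C7 vinyl group and frees O3 while the O5 silyl ether stays; methanol as solvent makes any ester exchange invisible.

Step 7
Reactants: 9 methyl 3-hydroxy-5-(TESO)-2,4,6-trimethyloct-7-enoate from step 6
Product: 10 methyl (2R,3R,4R,5S,6S)-3-(tert-butyldimethylsilyloxy)-2,4,6-trimethyl-5-(triethylsilyloxy)oct-7-enoate
Conditions: TBSOTf, 2,6-lutidine, CH2Cl2, 0 °C → rt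
Reagents that add atoms: tert-butyldimethylsilyl trifluoromethanesulfonate, CC(C)(C)[Si](C)(C)OS(=O)(=O)C(F)(F)F
Why: Silyl triflate silylation of a hindered β-hydroxy ester; the robust TBS group goes on the oxygen that must stay protected until the last step.

Step 8
Reactants: 10 methyl 3-(TBSO)-5-(TESO)-2,4,6-trimethyloct-7-enoate from step 7
Product: 12 methyl (2R,3R,4R,5R,6R)-3-(tert-butyldimethylsilyloxy)-2,4,6-trimethyl-7-oxo-5-(triethylsilyloxy)heptanoate, via secondary ozonide 11 (not isolated)
Conditions: O3, CH2Cl2, −78 °C; then PPh3, −78 °C → rt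
Reagents that add atoms: ozone, [O-][O+]=O
Why: Ozonolysis with reductive work-up (cycloaddition, cycloreversion and recombination to ozonide 11, then reduction by PPh3) cleaves the only alkene; the α-branched aldehyde is used at once so that C6 is not epimerised.

Step 9
Reactants: 13 pentan-3-one; 14 propanoic anhydride
Product: 16 4-methylheptane-3,5-dione, via difluoroboron diketonate 15 (not isolated)
Conditions: BF3·OEt2, 0 °C → rt; then NaOAc, H2O, reflux
Reagents that add atoms: none
Why: BF3-promoted C-acylation of a ketone by an anhydride through its enol; the product is held as chelate 15, which stops further acylation and is hydrolysed by hot aqueous NaOAc, and acylation at a methylene carbon is the normal outcome under these acidic conditions.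

Step 10
Reactants: 16 4-methylheptane-3,5-dione (2.5 equiv); 12 aldehyde from step 8
Product: 18 methyl (2R,3R,4R,5S,6S)-3-(tert-butyldimethylsilyloxy)-7-hydroxy-2,4,6,8,10-pentamethyl-9,11-dioxo-5-(triethylsilyloxy)tridecanoate (C7/C8/C10 diastereomer mixture), via dilithium dienediolate 17 (not isolated)
Conditions: LiN(iPr)2 (5 equiv), THF, −78 → 0 °C; then 12, −78 °C; aq. NH4Cl
Reagents that add atoms: none
Why: Aldol addition of a 1,3-diketone dianion: the more basic terminal carbanion of 17 adds to the aldehyde at −78 °C faster than it enolises it or attacks the hindered methyl ester; the new centres at C7, C8 and C10 do not matter because all become sp2 in steps 11 and 12.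

Step 11
Reactants: 18 aldol adduct from step 10
Product: 19 methyl (2R,3R,4R,5R,6R)-3-(tert-butyldimethylsilyloxy)-2,4,6,8,10-pentamethyl-7,9,11-trioxo-5-(triethylsilyloxy)tridecanoate (C8/C10 epimers in equilibrium with enol forms)
Conditions: Dess–Martin periodinane, NaHCO3, CH2Cl2, rt
Reagents that add atoms: none
Why: Dess–Martin oxidation of the secondary carbinol under buffered, non-basic conditions should give the 1,3,5-triketone without touching C6.

Step 12
Reactants: 19 triketone from step 11
Product: 20 methyl (2R,3R,4R,5R,6R)-3-(tert-butyldimethylsilyloxy)-6-(6-ethyl-3,5-dimethyl-4-oxo-4H-pyran-2-yl)-2,4-dimethyl-5-(triethylsilyloxy)heptanoate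
Conditions: PPh3, CCl4, THF, rt
Reagents that add atoms: none
Why: Cyclodehydration of a 1,3,5-triketone to a 4-pyranone under nearly neutral conditions: one terminal enol oxygen is activated as its oxyphosphonium salt and the other closes the six-membered ring by addition–elimination (O on C7 to C11); conditions of this type are used where a stereocentre next to the ring (here C6) has to survive.

Step 13
Reactants: 20 pyranone methyl ester from step 12
Product: 21 (2R,3R,4R,5R,6R)-3-(tert-butyldimethylsilyloxy)-6-(6-ethyl-3,5-dimethyl-4-oxo-4H-pyran-2-yl)-2,4-dimethyl-5-(triethylsilyloxy)heptanoic acid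
Conditions: Me3SnOH, ClCH2CH2Cl, 80 °C; then 0.1 M aq. HCl, 0 °C
Reagents that add atoms: trimethyltin hydroxide, C[Sn](C)(C)O
Why: Me3SnOH cleaves methyl esters through a tin carboxylate under nearly neutral conditions, which avoids the hydroxide that could epimerise C2, eliminate the β-silyloxy group or open the pyranone; both silyl ethers should survive.

Step 14
Reactants: 22 propan-1-ol; 2 but-3-en-2-yl acetate (2 equiv)
Product: 23 (3S,4R)-4-methylhex-5-en-3-ol
Conditions: [Ir(cod)Cl]2 (2.5 mol %), (R)-SEGPHOS (5 mol %), 4-chloro-3-nitrobenzoic acid (10 mol %), Cs2CO3 (20 mol %), THF, 90 °C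
Reagents that add atoms: none
Why: The same iridium-catalysed anti-crotylation as in step 2, here as a single addition to the aldehyde formed in situ from propan-1-ol; the (E)-σ-crotyl chair transition state gives the anti pair and the antipodal ligand gives the (3S,4R) enantiomer, whose methyl-bearing carbon becomes C6'.

Step 15
Reactants: 23 (3S,4R)-4-methylhex-5-en-3-ol
Product: 24 triethyl{[(3S,4R)-4-methylhex-5-en-3-yl]oxy}silane
Conditions: TESOTf, 2,6-lutidine, CH2Cl2, −78 °C
Reagents that add atoms: triethylsilyl trifluoromethanesulfonate, CC[Si](CC)(CC)OS(=O)(=O)C(F)(F)F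
Why: Silylation of the secondary alcohol with the same group as on O5 of the acid, so that both come off together in step 19.

Step 16
Reactants: 24 TES ether from step 15
Product: 26 (2S,3S)-2-methyl-3-(triethylsilyloxy)pentanal, via secondary ozonide 25 (not isolated)
Conditions: O3, CH2Cl2, −78 °C; then PPh3, −78 °C → rt
Reagents that add atoms: ozone, [O-][O+]=O
Why: Ozonolysis with reductive work-up through ozonide 25 gives the α-methyl-β-silyloxy aldehyde, which is used crude to avoid epimerisation.

Step 17
Reactants: 13 pentan-3-one; 26 (2S,3S)-2-methyl-3-(triethylsilyloxy)pentanal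
Product: 28 (4R,5R,6R,7S)-5-hydroxy-4,6-dimethyl-7-(triethylsilyloxy)nonan-3-one, via boron enolate 27 (not isolated)
Conditions: Cy2BCl, Et3N, Et2O, 0 °C; then 26, −78 → −20 °C; H2O2, MeOH, pH 7 buffer, 0 °C
Reagents that add atoms: none
Why: Boron-mediated anti aldol: Cy2BCl/Et3N gives the (E)-enol borinate 27, whose chair (Zimmerman–Traxler) transition state gives the 4',5'-anti relation, and the α-methyl aldehyde is attacked on its Felkin–Anh face (the matched case for an (E)-enolate), giving 5',6'-syn. Together these place the C4' and C6' methyl groups anti, which is all that survives once C5' becomes non-stereogenic.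

Step 18
Reactants: 21 acid from step 13; 28 hydroxy ketone from step 17
Product: 30 (4R,5R,6R,7S)-4,6-dimethyl-3-oxo-7-(triethylsilyloxy)nonan-5-yl (2R,3R,4R,5R,6R)-3-(tert-butyldimethylsilyloxy)-6-(6-ethyl-3,5-dimethyl-4-oxo-4H-pyran-2-yl)-2,4-dimethyl-5-(triethylsilyloxy)heptanoate, via mixed anhydride 29 (not isolated)
Conditions: 2,4,6-trichlorobenzoyl chloride, Et3N, THF, rt; then 28, 4-(dimethylamino)pyridine, toluene, rt → 50 °C
Reagents that add atoms: none
Why: Yamaguchi esterification: in mixed anhydride 29 the shielded aroyl carbonyl directs 4-(dimethylamino)pyridine to the aliphatic carbonyl, and the acylpyridinium salt acylates the hindered secondary alcohol; 28 has one ketone and no second free hydroxyl, and the configuration at C5' is immaterial.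

Step 19
Reactants: 30 bis(TES) ester from step 18
Product: 31 (4R,5R,6S,7S)-7-hydroxy-4,6-dimethyl-3-oxononan-5-yl (2R,3R,4R,5R,6R)-3-(tert-butyldimethylsilyloxy)-6-(6-ethyl-3,5-dimethyl-4-oxo-4H-pyran-2-yl)-5-hydroxy-2,4-dimethylheptanoate
Conditions: HF·pyridine, pyridine, THF, 0 °C → rt
Reagents that add atoms: none
Why: Buffered HF·pyridine removes the two secondary TES ethers much faster than the hindered TBS ether at O3; the diol is oxidised at once so that the free O5 hydroxyl cannot lactonise onto C1 and the acyl group cannot migrate to O7'.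

Step 20
Reactants: 31 diol from step 19
Product: 32 (4R,6R)-4,6-dimethyl-3,7-dioxononan-5-yl (2R,3R,4S,6S)-3-(tert-butyldimethylsilyloxy)-6-(6-ethyl-3,5-dimethyl-4-oxo-4H-pyran-2-yl)-2,4-dimethyl-5-oxoheptanoate
Conditions: Dess–Martin periodinane, NaHCO3, CH2Cl2, 0 °C → rt
Reagents that add atoms: none
Why: Dess–Martin oxidation of both secondary carbinols under buffered conditions creates the C5 ketone and the second ketone of the alcohol part, whose arms thereby become identical so that C5' ceases to be a stereocentre; the non-basic medium protects C6 and the β-acyloxy ketones.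

Step 21
Reactants: 32 TBS ether from step 20
Product: 33 (4R,6R)-4,6-dimethyl-3,7-dioxononan-5-yl (2R,3R,4S,6S)-6-(6-ethyl-3,5-dimethyl-4-oxo-4H-pyran-2-yl)-3-hydroxy-2,4-dimethyl-5-oxoheptanoate
Conditions: HF·pyridine, THF, 0 °C → rt
Reagents that add atoms: none
Why: Acidic fluoride cleaves the remaining silyl ether without the basic conditions that would cause retro-aldol cleavage, epimerisation at C6 or elimination of the carboxylate.

## Compound list

1 | but-3-en-2-ol (racemic) | CC(O)C=C | starting material
2 | but-3-en-2-yl acetate (racemic) | CC(OC(C)=O)C=C | intermediate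
3 | 2-methylpropane-1,3-diol | CC(CO)CO | starting material
4 | (3S,4S)-2,4-dimethylhex-5-ene-1,3-diol (both C2 epimers; not isolated) | C=C[C@H](C)[C@H](O)C(C)CO | intermediate
5 | (3S,4S,6S,7S)-3,5,7-trimethylnona-1,8-diene-4,6-diol | C=C[C@H](C)[C@H](O)C(C)[C@@H](O)[C@@H](C)C=C | intermediate
6 | (2S,3R,4R,5R,6S)-2-[(2S)-but-3-en-2-yl]-6-(iodomethyl)-3,5-dimethyloxan-4-ol | C=C[C@H](C)[C@H](O1)[C@H](C)[C@@H](O)[C@@H](C)[C@H]1CI | intermediate
7 | (2S,3S,4R,5S,6S)-2-[(2S)-but-3-en-2-yl]-6-(iodomethyl)-3,5-dimethyl-4-(triethylsilyloxy)oxane | C=C[C@H](C)[C@H](O1)[C@H](C)[C@@H](O[Si](CC)(CC)CC)[C@@H](C)[C@H]1CI | intermediate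
8 | methyl (2R)-2-[(2R,3S,4R,5S,6S)-6-(iodomethyl)-3,5-dimethyl-4-(triethylsilyloxy)oxan-2-yl]propanoate | COC(=O)[C@H](C)[C@H](O1)[C@H](C)[C@@H](O[Si](CC)(CC)CC)[C@@H](C)[C@H]1CI | intermediate
9 | methyl (2R,3R,4S,5S,6S)-3-hydroxy-2,4,6-trimethyl-5-(triethylsilyloxy)oct-7-enoate | COC(=O)[C@H](C)[C@H](O)[C@H](C)[C@@H](O[Si](CC)(CC)CC)[C@@H](C)C=C | intermediate
10 | methyl (2R,3R,4R,5S,6S)-3-(tert-butyldimethylsilyloxy)-2,4,6-trimethyl-5-(triethylsilyloxy)oct-7-enoate | COC(=O)[C@H](C)[C@H](O[Si](C)(C)C(C)(C)C)[C@H](C)[C@@H](O[Si](CC)(CC)CC)[C@@H](C)C=C | intermediate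
11 | methyl (2R,3R,4R,5R,6R)-3-(tert-butyldimethylsilyloxy)-2,4-dimethyl-6-(1,2,4-trioxolan-3-yl)-5-(triethylsilyloxy)heptanoate (secondary ozonide, epimers at the ring carbon; not isolated) | COC(=O)[C@H](C)[C@H](O[Si](C)(C)C(C)(C)C)[C@H](C)[C@@H](O[Si](CC)(CC)CC)[C@@H](C)C1OCOO1 | intermediate
12 | methyl (2R,3R,4R,5R,6R)-3-(tert-butyldimethylsilyloxy)-2,4,6-trimethyl-7-oxo-5-(triethylsilyloxy)heptanoate | COC(=O)[C@H](C)[C@H](O[Si](C)(C)C(C)(C)C)[C@H](C)[C@@H](O[Si](CC)(CC)CC)[C@@H](C)C=O | intermediate
13 | pentan-3-one | CCC(=O)CC | starting material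
14 | propanoic anhydride | CCC(=O)OC(=O)CC | starting material
15 | difluoroboron chelate of 4-methylheptane-3,5-dione (4,6-diethyl-2,2-difluoro-5-methyl-1,3,2-dioxaborinine; not isolated) | CCC1=[O+][B-](F)(F)OC(CC)=C1C | intermediate
16 | 4-methylheptane-3,5-dione | CCC(=O)C(C)C(=O)CC | intermediate
17 | dilithium 4-methylhepta-2,4-diene-3,5-diolate (dianion of 16; not isolated) | [Li+].[Li+].CC=C([O-])C(C)=C([O-])CC | intermediate
18 | methyl (2R,3R,4R,5S,6S)-3-(tert-butyldimethylsilyloxy)-7-hydroxy-2,4,6,8,10-pentamethyl-9,11-dioxo-5-(triethylsilyloxy)tridecanoate (mixture at C7, C8, C10) | COC(=O)[C@H](C)[C@H](O[Si](C)(C)C(C)(C)C)[C@H](C)[C@@H](O[Si](CC)(CC)CC)[C@@H](C)C(O)C(C)C(=O)C(C)C(=O)CC | intermediate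
19 | methyl (2R,3R,4R,5R,6R)-3-(tert-butyldimethylsilyloxy)-2,4,6,8,10-pentamethyl-7,9,11-trioxo-5-(triethylsilyloxy)tridecanoate (C8/C10 epimers, enol forms) | COC(=O)[C@H](C)[C@H](O[Si](C)(C)C(C)(C)C)[C@H](C)[C@@H](O[Si](CC)(CC)CC)[C@@H](C)C(=O)C(C)C(=O)C(C)C(=O)CC | intermediate
20 | methyl (2R,3R,4R,5R,6R)-3-(tert-butyldimethylsilyloxy)-6-(6-ethyl-3,5-dimethyl-4-oxo-4H-pyran-2-yl)-2,4-dimethyl-5-(triethylsilyloxy)heptanoate | COC(=O)[C@H](C)[C@H](O[Si](C)(C)C(C)(C)C)[C@H](C)[C@@H](O[Si](CC)(CC)CC)[C@@H](C)c1oc(CC)c(C)c(=O)c1C | intermediate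
21 | (2R,3R,4R,5R,6R)-3-(tert-butyldimethylsilyloxy)-6-(6-ethyl-3,5-dimethyl-4-oxo-4H-pyran-2-yl)-2,4-dimethyl-5-(triethylsilyloxy)heptanoic acid | OC(=O)[C@H](C)[C@H](O[Si](C)(C)C(C)(C)C)[C@H](C)[C@@H](O[Si](CC)(CC)CC)[C@@H](C)c1oc(CC)c(C)c(=O)c1C | intermediate
22 | propan-1-ol | CCCO | starting material
23 | (3S,4R)-4-methylhex-5-en-3-ol | CC[C@H](O)[C@H](C)C=C | intermediate
24 | triethyl{[(3S,4R)-4-methylhex-5-en-3-yl]oxy}silane | CC[C@H](O[Si](CC)(CC)CC)[C@H](C)C=C | intermediate
25 | triethyl{[(2S,3S)-2-(1,2,4-trioxolan-3-yl)pentan-3-yl]oxy}silane (secondary ozonide, epimers at the ring carbon; not isolated) | CC[C@H](O[Si](CC)(CC)CC)[C@H](C)C1OCOO1 | intermediate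
26 | (2S,3S)-2-methyl-3-(triethylsilyloxy)pentanal | CC[C@H](O[Si](CC)(CC)CC)[C@H](C)C=O | intermediate
27 | (E)-dicyclohexyl(pent-2-en-3-yloxy)borane (not isolated) | C/C=C(CC)/OB(C1CCCCC1)C1CCCCC1 | intermediate
28 | (4R,5R,6R,7S)-5-hydroxy-4,6-dimethyl-7-(triethylsilyloxy)nonan-3-one | CCC(=O)[C@H](C)[C@H](O)[C@@H](C)[C@H](CC)O[Si](CC)(CC)CC | intermediate
29 | (2R,3R,4R,5R,6R)-3-(tert-butyldimethylsilyloxy)-6-(6-ethyl-3,5-dimethyl-4-oxo-4H-pyran-2-yl)-2,4-dimethyl-5-(triethylsilyloxy)heptanoic 2,4,6-trichlorobenzoic anhydride (not isolated) | O=C(OC(=O)c1c(Cl)cc(Cl)cc1Cl)[C@H](C)[C@H](O[Si](C)(C)C(C)(C)C)[C@H](C)[C@@H](O[Si](CC)(CC)CC)[C@@H](C)c1oc(CC)c(C)c(=O)c1C | intermediate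
30 | (4R,5R,6R,7S)-4,6-dimethyl-3-oxo-7-(triethylsilyloxy)nonan-5-yl (2R,3R,4R,5R,6R)-3-(tert-butyldimethylsilyloxy)-6-(6-ethyl-3,5-dimethyl-4-oxo-4H-pyran-2-yl)-2,4-dimethyl-5-(triethylsilyloxy)heptanoate | CCC(=O)[C@H](C)[C@H](OC(=O)[C@H](C)[C@H](O[Si](C)(C)C(C)(C)C)[C@H](C)[C@@H](O[Si](CC)(CC)CC)[C@@H](C)c1oc(CC)c(C)c(=O)c1C)[C@@H](C)[C@H](CC)O[Si](CC)(CC)CC | intermediate
31 | (4R,5R,6S,7S)-7-hydroxy-4,6-dimethyl-3-oxononan-5-yl (2R,3R,4R,5R,6R)-3-(tert-butyldimethylsilyloxy)-6-(6-ethyl-3,5-dimethyl-4-oxo-4H-pyran-2-yl)-5-hydroxy-2,4-dimethylheptanoate | CCC(=O)[C@H](C)[C@H](OC(=O)[C@H](C)[C@H](O[Si](C)(C)C(C)(C)C)[C@H](C)[C@@H](O)[C@@H](C)c1oc(CC)c(C)c(=O)c1C)[C@@H](C)[C@@H](O)CC | intermediate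
32 | (4R,6R)-4,6-dimethyl-3,7-dioxononan-5-yl (2R,3R,4S,6S)-3-(tert-butyldimethylsilyloxy)-6-(6-ethyl-3,5-dimethyl-4-oxo-4H-pyran-2-yl)-2,4-dimethyl-5-oxoheptanoate | CCC(=O)[C@H](C)C(OC(=O)[C@H](C)[C@H](O[Si](C)(C)C(C)(C)C)[C@H](C)C(=O)[C@@H](C)c1oc(CC)c(C)c(=O)c1C)[C@@H](C)C(=O)CC | intermediate
33 | (4R,6R)-4,6-dimethyl-3,7-dioxononan-5-yl (2R,3R,4S,6S)-6-(6-ethyl-3,5-dimethyl-4-oxo-4H-pyran-2-yl)-3-hydroxy-2,4-dimethyl-5-oxoheptanoate | CCC(=O)[C@H](C)C(OC(=O)[C@H](C)[C@H](O)[C@H](C)C(=O)[C@@H](C)c1oc(CC)c(C)c(=O)c1C)[C@@H](C)C(=O)CC | target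

## Step count and least certain steps

Total step count: 21. Longest linear sequence: 16 (steps 1–8, 10–13 and 18–21).

**Step 2 (key step).** The second crotylation is slower than the first and must override the 1,2-induction of the α-methyl group in the transient β-hydroxy aldehyde. The reaction may therefore stall at 4 or leak into syn units and the mismatched diastereomer, which are hard to separate from 5.

Fallback (sets out from 3, returns at 5): the two C–C bonds are made one at a time with a stoichiometric chiral crotylborane.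
- Diol 3 is monosilylated (NaH, TESCl) to 2-methyl-3-(triethylsilyloxy)propan-1-ol F1 and oxidised (Swern) to 2-methyl-3-(triethylsilyloxy)propanal F2.
- F2 is treated with the enantiomer of (E)-crotyldiisopinocampheylborane that gives the (3S,4S) anti adduct, (3S,4S)-2,4-dimethyl-1-(triethylsilyloxy)hex-5-en-3-ol F3. Both C2 epimers form and converge later.
- Silylation gives (3S,4S)-2,4-dimethyl-1,3-bis(triethylsilyloxy)hex-5-ene F4. Swern conditions convert its primary silyl ether directly into (3S,4S)-2,4-dimethyl-3-(triethylsilyloxy)hex-5-enal F5.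
- A second crotylboration with the same reagent gives (3S,4S,6S,7S)-3,5,7-trimethyl-6-(triethylsilyloxy)nona-1,8-dien-4-ol F6, and HF·pyridine returns 5.

**Step 3.** End selectivity may be lost, through cyclisation by the other hydroxyl or iodine-promoted equilibration between the two iodoethers. That would scramble the assignment of C1 and C7 and with it the configuration at C4.

Fallback (sets out from 5, returns at 10): the ends are told apart by separation instead of by a selective cyclisation.
- Ozonolysis of 5 with one equivalent of ozone gives two regioisomeric lactols, because each mono-aldehyde is captured by its δ-hydroxyl. The wanted one is (3R,4R,5S,6S)-6-[(2S)-but-3-en-2-yl]-3,5-dimethyloxane-2,4-diol F7 (C1 aldehyde closed on O5). The other, (3R,4R,5R,6S)-6-[(2S)-but-3-en-2-yl]-3,5-dimethyloxane-2,4-diol F8 (C7 aldehyde closed on O3), is removed by chromatography.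
- F7 is oxidised at the lactol carbon only (2,2,6,6-tetramethylpiperidin-1-oxyl, PhI(OAc)2) to (3R,4R,5S,6S)-6-[(2S)-but-3-en-2-yl]-4-hydroxy-3,5-dimethyloxan-2-one F9.
- Silylation (TBSOTf) gives (3R,4R,5R,6S)-6-[(2S)-but-3-en-2-yl]-4-(tert-butyldimethylsilyloxy)-3,5-dimethyloxan-2-one F10.
- NaOMe/MeOH opens the lactone to methyl (2R,3R,4R,5S,6S)-3-(tert-butyldimethylsilyloxy)-5-hydroxy-2,4,6-trimethyloct-7-enoate F11, and TESOTf at O5 gives 10.
- This road is shorter but can use at most half of the material.

**Step 10.** The strongly basic dianion may enolise the α-branched aldehyde (epimerisation at C6) or cause β-elimination of the O5 silyloxy group. Attack on the C1 ester is less likely.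

Fallback (sets out from 16 and 12, returns at 18): the same C7–C8 bond is made under Lewis-acid instead of strong-base conditions. Diketone 16 is converted (Me3SiCl/Et3N, then LiN(iPr)2/Me3SiCl) into 4-methyl-3,5-bis(trimethylsilyloxy)hepta-2,4-diene F12. Its terminal carbon adds to 12 in a BF3·OEt2-mediated vinylogous Mukaiyama aldol reaction at −78 °C, and aqueous work-up gives 18.

**Step 13.** Substitution at the hindered, α-branched and β-silyloxylated ester carbonyl may be slow or incomplete. Forcing it risks loss of the TES group or epimerisation at C2.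

Fallback (sets out from 20, returns at 21): a reduction–oxidation detour replaces acyl substitution. Ester 20 is reduced with iBu2AlH at −78 °C to (2R,3R,4R,5R,6R)-3-(tert-butyldimethylsilyloxy)-6-(6-ethyl-3,5-dimethyl-4-oxo-4H-pyran-2-yl)-2,4-dimethyl-5-(triethylsilyloxy)heptanal F13; the tetrasubstituted, cross-conjugated pyranone carbonyl is a poor hydride acceptor. Pinnick oxidation (NaClO2, NaH2PO4, 2-methylbut-2-ene) then gives 21.

**Step 18.** Acylation is slow because both partners are α-branched. During long exposure to base and nucleophilic catalyst the activated acid can epimerise at C2 or lose the β-silyloxy group through a ketene, and 28 can undergo retro-aldol cleavage.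

Fallback (sets out from 20 and 28, returns at 32): the ester is formed by hydride transfer instead of acyl substitution (Evans–Tishchenko coupling).
- Aldehyde F13, made from 20 as above, and β-hydroxy ketone 28 are treated with catalytic SmI2 (divalent samarium) in THF at −10 °C. The hemiacetal formed at O5' delivers its hydride to the C3' ketone and gives (3R,4S,5S,6R,7S)-3-hydroxy-4,6-dimethyl-7-(triethylsilyloxy)nonan-5-yl (2R,3R,4R,5R,6R)-3-(tert-butyldimethylsilyloxy)-6-(6-ethyl-3,5-dimethyl-4-oxo-4H-pyran-2-yl)-2,4-dimethyl-5-(triethylsilyloxy)heptanoate F14.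
- HF·pyridine/pyridine removes both TES groups to give (3R,4S,6S,7S)-3,7-dihydroxy-4,6-dimethylnonan-5-yl (2R,3R,4R,5R,6R)-3-(tert-butyldimethylsilyloxy)-6-(6-ethyl-3,5-dimethyl-4-oxo-4H-pyran-2-yl)-5-hydroxy-2,4-dimethylheptanoate F15 (C5' as in F14).
- Dess–Martin oxidation of its three carbinols gives 32.

## Further compounds

F1 | step 2 | 2-methyl-3-(triethylsilyloxy)propan-1-ol (racemic) | CC(CO)CO[Si](CC)(CC)CC
F2 | step 2 | 2-methyl-3-(triethylsilyloxy)propanal (racemic) | CC(C=O)CO[Si](CC)(CC)CC
F3 | step 2 | (3S,4S)-2,4-dimethyl-1-(triethylsilyloxy)hex-5-en-3-ol (both C2 epimers) | C=C[C@H](C)[C@H](O)C(C)CO[Si](CC)(CC)CC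
F4 | step 2 | (3S,4S)-2,4-dimethyl-1,3-bis(triethylsilyloxy)hex-5-ene (both C2 epimers) | C=C[C@H](C)[C@H](O[Si](CC)(CC)CC)C(C)CO[Si](CC)(CC)CC
F5 | step 2 | (3S,4S)-2,4-dimethyl-3-(triethylsilyloxy)hex-5-enal (both C2 epimers) | C=C[C@H](C)[C@H](O[Si](CC)(CC)CC)C(C)C=O
F6 | step 2 | (3S,4S,6S,7S)-3,5,7-trimethyl-6-(triethylsilyloxy)nona-1,8-dien-4-ol (both C5 epimers) | C=C[C@H](C)[C@H](O)C(C)[C@@H](O[Si](CC)(CC)CC)[C@@H](C)C=C
F7 | step 3 | (3R,4R,5S,6S)-6-[(2S)-but-3-en-2-yl]-3,5-dimethyloxane-2,4-diol (anomers) | OC1[C@H](C)[C@H](O)[C@H](C)[C@@H](O1)[C@@H](C)C=C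
F8 | step 3 | (3R,4R,5R,6S)-6-[(2S)-but-3-en-2-yl]-3,5-dimethyloxane-2,4-diol (anomers) | C=C[C@H](C)[C@H](O1)[C@H](C)[C@@H](O)[C@@H](C)C1O
F9 | step 3 | (3R,4R,5S,6S)-6-[(2S)-but-3-en-2-yl]-4-hydroxy-3,5-dimethyloxan-2-one | O=C1[C@H](C)[C@H](O)[C@H](C)[C@@H](O1)[C@@H](C)C=C
F10 | step 3 | (3R,4R,5R,6S)-6-[(2S)-but-3-en-2-yl]-4-(tert-butyldimethylsilyloxy)-3,5-dimethyloxan-2-one | O=C1[C@H](C)[C@H](O[Si](C)(C)C(C)(C)C)[C@H](C)[C@@H](O1)[C@@H](C)C=C
F11 | step 3 | methyl (2R,3R,4R,5S,6S)-3-(tert-butyldimethylsilyloxy)-5-hydroxy-2,4,6-trimethyloct-7-enoate | COC(=O)[C@H](C)[C@H](O[Si](C)(C)C(C)(C)C)[C@H](C)[C@@H](O)[C@@H](C)C=C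
F12 | step 10 | 4-methyl-3,5-bis(trimethylsilyloxy)hepta-2,4-diene (mixture of geometric isomers) | CC=C(O[Si](C)(C)C)C(C)=C(CC)O[Si](C)(C)C
F13 | step 13 | (2R,3R,4R,5R,6R)-3-(tert-butyldimethylsilyloxy)-6-(6-ethyl-3,5-dimethyl-4-oxo-4H-pyran-2-yl)-2,4-dimethyl-5-(triethylsilyloxy)heptanal | O=C[C@H](C)[C@H](O[Si](C)(C)C(C)(C)C)[C@H](C)[C@@H](O[Si](CC)(CC)CC)[C@@H](C)c1oc(CC)c(C)c(=O)c1C
F14 | step 18 | (3R,4S,5S,6R,7S)-3-hydroxy-4,6-dimethyl-7-(triethylsilyloxy)nonan-5-yl (2R,3R,4R,5R,6R)-3-(tert-butyldimethylsilyloxy)-6-(6-ethyl-3,5-dimethyl-4-oxo-4H-pyran-2-yl)-2,4-dimethyl-5-(triethylsilyloxy)heptanoate | CC[C@@H](O)[C@H](C)[C@H](OC(=O)[C@H](C)[C@H](O[Si](C)(C)C(C)(C)C)[C@H](C)[C@@H](O[Si](CC)(CC)CC)[C@@H](C)c1oc(CC)c(C)c(=O)c1C)[C@@H](C)[C@H](CC)O[Si](CC)(CC)CC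
F15 | step 18 | (3R,4S,6S,7S)-3,7-dihydroxy-4,6-dimethylnonan-5-yl (2R,3R,4R,5R,6R)-3-(tert-butyldimethylsilyloxy)-6-(6-ethyl-3,5-dimethyl-4-oxo-4H-pyran-2-yl)-5-hydroxy-2,4-dimethylheptanoate (C5' as in F14) | CC[C@@H](O)[C@H](C)[C@H](OC(=O)[C@H](C)[C@H](O[Si](C)(C)C(C)(C)C)[C@H](C)[C@@H](O)[C@@H](C)c1oc(CC)c(C)c(=O)c1C)[C@@H](C)[C@@H](O)CC
A1 | alternative 1 | tert-butyl (2R,3R,4R,5R,6R)-3-(tert-butyldimethylsilyloxy)-6-(6-ethyl-3,5-dimethyl-4-oxo-4H-pyran-2-yl)-2,4-dimethyl-5-(triethylsilyloxy)heptanoate | CC(C)(C)OC(=O)[C@H](C)[C@H](O[Si](C)(C)C(C)(C)C)[C@H](C)[C@@H](O[Si](CC)(CC)CC)[C@@H](C)c1oc(CC)c(C)c(=O)c1C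
A2 | alternative 1 | tert-butyl (2R,3R,4R,5R,6R)-3-(tert-butyldimethylsilyloxy)-2,4,6,8,10-pentamethyl-7,9,11-trioxo-5-(triethylsilyloxy)tridecanoate | CC(C)(C)OC(=O)[C@H](C)[C@H](O[Si](C)(C)C(C)(C)C)[C@H](C)[C@@H](O[Si](CC)(CC)CC)[C@@H](C)C(=O)C(C)C(=O)C(C)C(=O)CC
A3 | alternative 2 | 2,3-trans-2-[(S)-1-(benzyloxy)propan-2-yl]-3,5-dimethyl-2,3-dihydro-4H-pyran-4-one | C1=C(C)C(=O)[C@H](C)[C@H](O1)[C@@H](C)COCc2ccccc2
A4 | alternative 2 | (S)-3-(benzyloxy)-2-methylpropanal | O=C[C@@H](C)COCc1ccccc1
A5 | alternative 2 | (1E,3Z)-1-methoxy-2-methyl-3-(trimethylsilyloxy)penta-1,3-diene | CO/C=C(C)/C(O[Si](C)(C)C)=C/C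
A6 | alternative 3 | meso anti,anti-3-(tert-butyldimethylsilyloxy)-2,4-dimethylpentane-1,5-diol | OC[C@H](C)[C@H](O[Si](C)(C)C(C)(C)C)[C@H](C)CO
A7 | alternative 3 | tert-butyl[(2,4-dimethylpenta-1,4-dien-3-yl)oxy]dimethylsilane | C=C(C)C(O[Si](C)(C)C(C)(C)C)C(C)=C
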